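7 % of the charged substrate was left at 2.50 min in the south-west run, and this examination starts from that reading.

common to all: free catalyst 50 µM
- south-west: substrate 0.018 M; reagent 0.075 M; run made earlier
- north-west: substrate 0.028 M; reagent 0.075 M; run made earlier
- north: substrate 0.046 M; reagent 0.075 M; run made earlier
- ash: substrate 0.050 M; reagent 0.0750 M; time 5.0 min
- maple: substrate 0.015 M; reagent 0.0750 M; time 1.2 min

- south-west (time / min: product / %, substrate / %): 0.417: 33, 68; 0.833: 55, 39; 1.33: 76, 24; 2.50: 96, 7; 5.00: 100, 0
- north-west (time / min: product / %, substrate / %): 0.417: 27, 72; 1.33: 65, 33; 2.50: 89, 10; 4.00: 96, 0; 5.00: 100, 1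
- north (time / min: product / %, substrate / %): 0.417: 20, 82; 0.833: 35, 63; 1.33: 51, 44; 2.50: 82, 18; 5.00: 98, 0

(standard deviation of a reading: 1.5 percentage points)

- amounts and yields of by-product count crystals too
- given per volume of solution although it is solid: crystals
- steps that have been proposed: catalyst intermediate D <-> free catalyst + product; crystals <-> by-product; catalyst intermediate B -> by-product + catalyst intermediate C; substrate + free catalyst -> catalyst intermediate A; reagent + catalyst intermediate A <-> catalyst intermediate B; catalyst intermediate C -> catalyst intermediate D

- which of the two ends with the higher amount of product, in percent of the substrate charged ("neither" if they lie within 2 percentage points) (ash / maple / neither)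
- product at the end, in percent of the substrate charged, ash
- product at the end, in percent of the substrate charged, maple

*What do you make of that reading?* On a logarithmic scale, the substrate has fallen 1.15 powers of ten. Dividing by the time gives the decade rate, the powers of ten of substrate lost per minute: 0.462 min⁻¹. Its inverse, 2.16 min, is the time for one decade.

*One reading?* No. South-west at 1.33 min gives 0.466 min⁻¹, so within the scatter the logarithm falls on a straight line: pseudo-first-order behaviour at this loading.

*Then maple?* Its [substrate] of 0.015 M lies near south-west's 0.018 M, so I borrow the rate. In 1.2 min that is 0.554 decades, leaving 27.9 %. The south-west columns at 1.33 min add to 100 %, so I count the rest as product: 72.1 %.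

*But is the rate a constant?* Not across loadings. The north run, with 18 % left at 2.50 min, reads 0.298 min⁻¹, slower than south-west. So ash, at 0.050 M, must borrow from north at 0.046 M. Over 5.0 min that makes 1.49 decades, leaving 3.24 % and giving 96.8 % product. Ash ends higher, on my reckoning.

The forecast also names ash, with 97 % for ash and 74 % for maple, higher than my maple figure, and says: “Ash closely resembles north, which reached 98% at 5 minutes”.

    catalyst intermediate D ⇌ free catalyst + product (K = 0.0440 M, k = 80.0 s⁻¹)
    crystals ⇌ by-product, rate k2*(cs2 - [by-product]) while solid is left; crystals form when [by-product] > cs2 (solubility = 1.90 mM, k = 2.00 s⁻¹)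
    catalyst intermediate B → by-product + catalyst intermediate C (k = 460 s⁻¹)
    substrate + free catalyst → catalyst intermediate A (k = 690 M⁻¹ s⁻¹)
    reagent + catalyst intermediate A ⇌ catalyst intermediate B (K = 1.50 M⁻¹, k = 5200 M⁻¹ s⁻¹)
    catalyst intermediate C → catalyst intermediate D (k = 15.0 s⁻¹)

The flasks give 97.0 % for ash and 75.9 % for maple, so ash ends higher. Maple's 24 % of substrate left reads as a decade rate of 0.517 min⁻¹, against the borrowed 0.462 min⁻¹. Now take the neighbour of maple with [free catalyst] cut to 3.0 × 10⁻⁵ M. If the decade rate scales with the catalyst charge, maple's own 0.517 min⁻¹ becomes 0.310 min⁻¹, which leaves 42.5 % of the substrate at 1.20 min. That neighbour holds 45 % of its substrate then, and 55.3 % product.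

The runs stem from a simulated flask with made-up constants.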